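**Strategy.** The cycloheptene is cut by a (4+3) disconnection. In the seven-membered ring C1(Me)=C2–C3–C4(Me)–C8–C9(O)–C10 (C4–C8 shared with the cyclopentane C4–C5–C6–C7–C8), the C1=C2 olefin and a C8=C9 olefin form a 1,4-diene across C10. A rhodium vinylcarbenoid cyclopropanation/divinylcyclopropane Cope cascade joins methyl 2-diazobut-3-enoate to 2-ethenyl-3-methylcyclopent-2-enone. It makes C1–C10 and C3–C4, closes the seven-membered ring and sets quaternary C4 under catalyst control. C8 and C9 are then relayed together by one hydroboration, and C7 by addition anti to the C9 branch.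

Key step: step 5

Remark on names: descriptors use azulene numbering (C3 = C7 above, C3a = C8, C4 = C9, C6 = C1, C8a = C4).
Assumption: the sense of induction of Rh2(S-DOSP)4 is taken from the established model for donor/acceptor carbenoids with terminal alkenes; if the opposite sense held, the R-catalyst would be used and nothing else would change.

Step 1
Reactants: 1 2-bromo-3-methylcyclopent-2-en-1-one; 2 tributyl(vinyl)stannane
Product: 3 2-ethenyl-3-methylcyclopent-2-en-1-one
Conditions: Pd2(dba)3 (2.5 mol %), AsPh3, CuI, NMP, 60 °C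
Reagents that add atoms: none
Why: Stille cross-coupling of an α-bromoenone (oxidative addition into C–Br, vinyl transfer from tin, reductive elimination) is standard and creates no stereocentre.

Step 2
Reactants: 4 methyl acetoacetate
Product: 5 methyl 2-diazo-3-oxobutanoate
Conditions: 4-acetamidobenzenesulfonyl azide, Et3N, MeCN, 0 °C to rt
Reagents that add atoms: 4-acetamidobenzenesulfonyl azide, CC(=O)Nc1ccc(cc1)S(=O)(=O)N=[N+]=[N-]
Why: Regitz diazo transfer to the active methylene of a β-keto ester is reliable.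

Step 3
Reactants: 5 methyl 2-diazo-3-oxobutanoate
Product: 6 methyl 2-diazo-3-hydroxybutanoate (racemic)
Conditions: NaBH4, MeOH, 0 °C
Reagents that add atoms: none
Why: Borohydride reduces the ketone while the diazo ester is inert at 0 °C, and the racemic carbinol centre is removed in step 4.

Step 4
Reactants: 6 methyl 2-diazo-3-hydroxybutanoate
Product: 7 methyl 2-diazobut-3-enoate
Conditions: POCl3, Et3N, CH2Cl2, 0 °C; used at once as a cold solution
Reagents that add atoms: none
Why: Dehydration through the dichlorophosphate (elimination) should give the vinyldiazoacetate, which is kept cold because it slowly cyclises to a pyrazole.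

Step 5
Reactants: 3 2-ethenyl-3-methylcyclopent-2-en-1-one; 7 methyl 2-diazobut-3-enoate
Product: 9 methyl (8aR)-8a-methyl-3-oxo-1,2,3,5,8,8a-hexahydroazulene-6-carboxylate, via divinylcyclopropane 8 (not isolated)
Conditions: Rh2(S-DOSP)4 (1 mol %), hexanes, slow addition of 7 (2 equiv) at −40 °C to rt, then 70 °C
Reagents that add atoms: none
Why: Rh2(S-DOSP)4 converts 7 into a donor/acceptor vinylcarbenoid that cyclopropanates the only accessible alkene of 3, the terminal vinyl group, end-on, placing the carbenoid vinyl cis to the cyclopentenyl residue and fixing the configuration of cyclopropane 8 under catalyst control (bonds C1–C10 and C1–C9). The cis-divinylcyclopropane then undergoes a [3,3]-sigmatropic (Cope) rearrangement through the obligatory boat transition state, breaking C1–C9 and forming C3–C4, which closes the seven-membered ring by three-to-seven ring expansion as a cyclohepta-1,4-diene with C1=C2 and C8=C9 in place. The closest known reaction type is the tandem cyclopropanation/Cope rearrangement (formal [4+3]) of vinyldiazoacetates with 1-vinylcycloalkenes, including 2-methyl-1-vinylcycloalkenes that give methyl-bearing quaternary ring-fusion carbons. The new stereocentre C4 is set by chirality transfer, because in the boat array the vinyl terminus C3 can reach only one face of the ring alkene carbon C4, so the catalyst-set (1S,2S) cyclopropane should map onto (R)-C4. The step needs site selectivity (the tetrasubstituted, conjugated ring alkene is inert to the bulky electrophilic carbenoid), cis diastereoselectivity and enantioface selectivity (both typical of donor/acceptor carbenoids with monosubstituted alkenes under prolinate catalysts). Because the C4 methyl must point toward the cyclopropane methylene in the boat, gentle heating is expected to be needed, and conjugation of the new C8=C9 bond with the ketone adds driving force.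

Step 6
Reactants: 9 methyl (8aR)-8a-methyl-3-oxo-1,2,3,5,8,8a-hexahydroazulene-6-carboxylate
Product: 10 methyl (3S,8aR)-3-hydroxy-8a-methyl-1,2,3,5,8,8a-hexahydroazulene-6-carboxylate
Conditions: (R)-2-methyl-CBS-oxazaborolidine (20 mol %), catecholborane, toluene, −78 °C
Reagents that add atoms: none
Why: CBS reduction with the alkylidene flank as the large group should deliver hydride to the same face of C7 as the future C8–H under reagent control, which is needed because the two faces of this carbonyl are barely differentiated by C4.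

Step 7
Reactants: 10 methyl (3S,8aR)-3-hydroxy-8a-methyl-1,2,3,5,8,8a-hexahydroazulene-6-carboxylate
Product: 11 methyl (3S,8aR)-3-[(tert-butyldimethylsilyl)oxy]-8a-methyl-1,2,3,5,8,8a-hexahydroazulene-6-carboxylate
Conditions: TBSCl, imidazole, DMF, rt
Reagents that add atoms: tert-butyldimethylsilyl chloride, CC(C)(C)[Si](C)(C)Cl
Why: Standard silylation turns the temporary C7 carbinol into a bulky allylic shield for one face of the exocyclic C8=C9 alkene.

Step 8
Reactants: 11 methyl (3S,8aR)-3-[(tert-butyldimethylsilyl)oxy]-8a-methyl-1,2,3,5,8,8a-hexahydroazulene-6-carboxylate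
Product: 12 methyl (3S,3aS,4S,8aR)-3-[(tert-butyldimethylsilyl)oxy]-4-hydroxy-8a-methyl-1,2,3,3a,4,5,8,8a-octahydroazulene-6-carboxylate
Conditions: BH3·THF, THF, 0 °C to rt; then NaBO3·4H2O, H2O, rt
Reagents that add atoms: sodium perborate, [Na+].[O-]OB=O
Why: Hydroboration–oxidation adds H and B syn from the face anti to the allylic silyl ether with boron on the less substituted C9 and oxidation with retention, so C8–H (trans to the C4 methyl) and C9–OH (cis to C8–H) should be set in one event while the electron-poor enoate C1=C2 reacts much more slowly.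

Step 9
Reactants: 12 methyl (3S,3aS,4S,8aR)-3-[(tert-butyldimethylsilyl)oxy]-4-hydroxy-8a-methyl-1,2,3,3a,4,5,8,8a-octahydroazulene-6-carboxylate
Product: 13 (3S,3aS,4S,8aR)-3-[(tert-butyldimethylsilyl)oxy]-6-(hydroxymethyl)-8a-methyl-1,2,3,3a,4,5,8,8a-octahydroazulen-4-ol
Conditions: DIBAL-H (3.5 equiv), CH2Cl2, −78 °C; Rochelle salt work-up
Reagents that add atoms: none
Why: DIBAL-H reduces the enoate 1,2 to the primary allylic alcohol and leaves the silyl ether and the stereocentres untouched.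

Step 10
Reactants: 13 (3S,3aS,4S,8aR)-3-[(tert-butyldimethylsilyl)oxy]-6-(hydroxymethyl)-8a-methyl-1,2,3,3a,4,5,8,8a-octahydroazulen-4-ol
Product: 15 (3S,3aS,4S,8aR)-3-[(tert-butyldimethylsilyl)oxy]-6,8a-dimethyl-1,2,3,3a,4,5,8,8a-octahydroazulen-4-ol, via allylic mesylate 14 (not isolated)
Conditions: MsCl (1.05 equiv), Et3N, CH2Cl2, −40 °C; then LiEt3BH (3 equiv), THF, 0 °C
Reagents that add atoms: none
Why: The primary allylic hydroxyl is sulfonylated much faster than the hindered secondary one, and SN2 displacement by triethylborohydride should give the C1 methyl without allylic transposition.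

Step 11
Reactants: 15 (3S,3aS,4S,8aR)-3-[(tert-butyldimethylsilyl)oxy]-6,8a-dimethyl-1,2,3,3a,4,5,8,8a-octahydroazulen-4-ol; 16 2,2-dimethyl-4H-1,3-benzodioxin-4-one
Product: 17 (3S,3aS,4S,8aR)-3-[(tert-butyldimethylsilyl)oxy]-6,8a-dimethyl-1,2,3,3a,4,5,8,8a-octahydroazulen-4-yl 2-hydroxybenzoate
Conditions: NaHMDS (1.1 equiv), THF, 0 °C; then 16, 0 °C to rt; AcOH quench
Reagents that add atoms: none
Why: Alkoxide addition–elimination at the carbonyl of the benzodioxinone with loss of acetone gives the salicylate with its phenol free, and acylation on oxygen leaves C9 untouched.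

Step 12
Reactants: 17 (3S,3aS,4S,8aR)-3-[(tert-butyldimethylsilyl)oxy]-6,8a-dimethyl-1,2,3,3a,4,5,8,8a-octahydroazulen-4-yl 2-hydroxybenzoate
Product: 18 (3S,3aR,4S,8aR)-3-hydroxy-6,8a-dimethyl-1,2,3,3a,4,5,8,8a-octahydroazulen-4-yl 2-hydroxybenzoate
Conditions: HF·pyridine, THF/pyridine, 0 °C to rt
Reagents that add atoms: none
Why: Fluoride-mediated desilylation under non-basic conditions frees the C7 carbinol, and acyl migration is not expected because O7 and O9 lie on opposite faces.

Step 13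
Reactants: 18 (3S,3aR,4S,8aR)-3-hydroxy-6,8a-dimethyl-1,2,3,3a,4,5,8,8a-octahydroazulen-4-yl 2-hydroxybenzoate
Product: 19 (3aS,4S,8aR)-6,8a-dimethyl-3-oxo-1,2,3,3a,4,5,8,8a-octahydroazulen-4-yl 2-hydroxybenzoate
Conditions: Dess–Martin periodinane, NaHCO3, CH2Cl2, 0 °C
Reagents that add atoms: none
Why: Buffered Dess–Martin oxidation is non-basic, so the C8 centre α to the new ketone should not epimerise and the β-acyloxy group should not eliminate.

Step 14
Reactants: 19 (3aS,4S,8aR)-6,8a-dimethyl-3-oxo-1,2,3,3a,4,5,8,8a-octahydroazulen-4-yl 2-hydroxybenzoate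
Product: 20 (3R,3aS,4S,8aR)-3-hydroxy-6,8a-dimethyl-3-(propan-2-yl)-1,2,3,3a,4,5,8,8a-octahydroazulen-4-yl 2-hydroxybenzoate
Conditions: i-PrMgCl (4 equiv), anhydrous CeCl3 (4 equiv), THF, −78 °C; aq. NH4Cl
Reagents that add atoms: isopropylmagnesium chloride, CC(C)[Mg]Cl
Why: Organocerium 1,2-addition should occur on the C7 face anti to the C9 branch and to the pseudo-axial C4 methyl, giving the hydroxyl cis to that methyl, while the first equivalent deprotonates the phenol so that the ester is deactivated and the weakly basic reagent avoids enolisation.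

**Compound list**

1 | 2-bromo-3-methylcyclopent-2-en-1-one | CC1=C(Br)C(=O)CC1 | starting material
2 | tributyl(vinyl)stannane | C=C[Sn](CCCC)(CCCC)CCCC | starting material
3 | 2-ethenyl-3-methylcyclopent-2-en-1-one | CC1=C(C=C)C(=O)CC1 | intermediate
4 | methyl acetoacetate | COC(=O)CC(C)=O | starting material
5 | methyl 2-diazo-3-oxobutanoate | COC(=O)C(=[N+]=[N-])C(C)=O | intermediate
6 | methyl 2-diazo-3-hydroxybutanoate (racemic) | COC(=O)C(=[N+]=[N-])C(C)O | intermediate
7 | methyl 2-diazobut-3-enoate | COC(=O)C(=[N+]=[N-])C=C | intermediate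
8 | methyl (1S,2S)-1-ethenyl-2-(2-methyl-5-oxocyclopent-1-en-1-yl)cyclopropane-1-carboxylate | COC(=O)[C@]1(C=C)C[C@H]1C1=C(C)CCC1=O | intermediate
9 | methyl (8aR)-8a-methyl-3-oxo-1,2,3,5,8,8a-hexahydroazulene-6-carboxylate | COC(=O)C1=CC[C@@]2(C)CCC(=O)C2=CC1 | intermediate
10 | methyl (3S,8aR)-3-hydroxy-8a-methyl-1,2,3,5,8,8a-hexahydroazulene-6-carboxylate | COC(=O)C1=CC[C@@]2(C)CC[C@H](O)C2=CC1 | intermediate
11 | methyl (3S,8aR)-3-[(tert-butyldimethylsilyl)oxy]-8a-methyl-1,2,3,5,8,8a-hexahydroazulene-6-carboxylate | COC(=O)C1=CC[C@@]2(C)CC[C@H](O[Si](C)(C)C(C)(C)C)C2=CC1 | intermediate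
12 | methyl (3S,3aS,4S,8aR)-3-[(tert-butyldimethylsilyl)oxy]-4-hydroxy-8a-methyl-1,2,3,3a,4,5,8,8a-octahydroazulene-6-carboxylate | COC(=O)C1=CC[C@@]2(C)CC[C@H](O[Si](C)(C)C(C)(C)C)[C@@H]2[C@@H](O)C1 | intermediate
13 | (3S,3aS,4S,8aR)-3-[(tert-butyldimethylsilyl)oxy]-6-(hydroxymethyl)-8a-methyl-1,2,3,3a,4,5,8,8a-octahydroazulen-4-ol | OCC1=CC[C@@]2(C)CC[C@H](O[Si](C)(C)C(C)(C)C)[C@@H]2[C@@H](O)C1 | intermediate
14 | [(3S,3aS,4S,8aR)-3-[(tert-butyldimethylsilyl)oxy]-4-hydroxy-8a-methyl-1,2,3,3a,4,5,8,8a-octahydroazulen-6-yl]methyl methanesulfonate | CS(=O)(=O)OCC1=CC[C@@]2(C)CC[C@H](O[Si](C)(C)C(C)(C)C)[C@@H]2[C@@H](O)C1 | intermediate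
15 | (3S,3aS,4S,8aR)-3-[(tert-butyldimethylsilyl)oxy]-6,8a-dimethyl-1,2,3,3a,4,5,8,8a-octahydroazulen-4-ol | CC1=CC[C@@]2(C)CC[C@H](O[Si](C)(C)C(C)(C)C)[C@@H]2[C@@H](O)C1 | intermediate
16 | 2,2-dimethyl-4H-1,3-benzodioxin-4-one | CC1(C)OC(=O)c2ccccc2O1 | starting material
17 | (3S,3aS,4S,8aR)-3-[(tert-butyldimethylsilyl)oxy]-6,8a-dimethyl-1,2,3,3a,4,5,8,8a-octahydroazulen-4-yl 2-hydroxybenzoate | CC1=CC[C@@]2(C)CC[C@H](O[Si](C)(C)C(C)(C)C)[C@@H]2[C@@H](OC(=O)c2ccccc2O)C1 | intermediate
18 | (3S,3aR,4S,8aR)-3-hydroxy-6,8a-dimethyl-1,2,3,3a,4,5,8,8a-octahydroazulen-4-yl 2-hydroxybenzoate | CC1=CC[C@@]2(C)CC[C@H](O)[C@@H]2[C@@H](OC(=O)c2ccccc2O)C1 | intermediate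
19 | (3aS,4S,8aR)-6,8a-dimethyl-3-oxo-1,2,3,3a,4,5,8,8a-octahydroazulen-4-yl 2-hydroxybenzoate | CC1=CC[C@@]2(C)CCC(=O)[C@@H]2[C@@H](OC(=O)c2ccccc2O)C1 | intermediate
20 | (3R,3aS,4S,8aR)-3-hydroxy-6,8a-dimethyl-3-(propan-2-yl)-1,2,3,3a,4,5,8,8a-octahydroazulen-4-yl 2-hydroxybenzoate | CC1=CC[C@@]2(C)CC[C@@](O)(C(C)C)[C@@H]2[C@@H](OC(=O)c2ccccc2O)C1 | target

**Totals.** Total step count: 14. Longest linear sequence: 13 steps (4 to 20, steps 2–14).

**Steps most likely to fail**

Step 5. The carbenoid may be diverted by the ketone oxygen or by self-reaction before it reaches the cross-conjugated vinyl group. The Cope step, slowed by the inward-pointing methyl, may also need temperatures at which reversible opening of the donor/acceptor cyclopropane erodes the enantiomeric purity. The fallback sets out from 3 and comes back at 9. The ketone is masked without double-bond migration (1,2-bis(trimethylsilyloxy)ethane, TMSOTf, CH2Cl2, −78 °C) to give 7-methyl-6-vinyl-1,4-dioxaspiro[4.4]non-6-ene F1. Cyclopropanation with 7 and Rh2(S-DOSP)4 at −78 °C is stopped at the isolable cyclopropane, methyl (1S,2S)-1-ethenyl-2-(7-methyl-1,4-dioxaspiro[4.4]non-6-en-6-yl)cyclopropane-1-carboxylate F2, whose purity can be checked. A separate thermal Cope rearrangement (toluene, 80–110 °C) should give the ethylene ketal of 9, methyl (8a'R)-8a'-methyl-1',2',5',8'-tetrahydro-8a'H-spiro[[1,3]dioxolane-2,3'-azulene]-6'-carboxylate F3, and PPTS in aqueous acetone returns 9.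

Step 8. Borane may approach from the face of the silyl ether (poor facial selectivity) or be consumed by the enoate. The fallback sets out from 9 and comes back at 12. It replaces substrate-controlled hydroboration by reagent-controlled conjugate borylation: CuCl with a chiral Josiphos-type bisphosphine, B2pin2, NaOtBu, MeOH, THF, with the ligand enantiomer chosen to place boron on the C9 face that becomes the α-oxygen. This should give methyl (3aR,4S,8aR)-8a-methyl-3-oxo-4-(4,4,5,5-tetramethyl-1,3,2-dioxaborolan-2-yl)-1,2,3,3a,4,5,8,8a-octahydroazulene-6-carboxylate F4, the copper enolate being protonated at C8 anti to the pseudo-axial C4 methyl. Oxidation (NaBO3) gives methyl (3aS,4S,8aR)-4-hydroxy-8a-methyl-3-oxo-1,2,3,3a,4,5,8,8a-octahydroazulene-6-carboxylate F5. Silylation (TESCl, imidazole) gives methyl (3aS,4S,8aR)-8a-methyl-3-oxo-4-[(triethylsilyl)oxy]-1,2,3,3a,4,5,8,8a-octahydroazulene-6-carboxylate F6. NaBH4 (MeOH, −20 °C) attacks C7 anti to the C9 branch and should give methyl (3S,3aR,4S,8aR)-3-hydroxy-8a-methyl-4-[(triethylsilyl)oxy]-1,2,3,3a,4,5,8,8a-octahydroazulene-6-carboxylate F7. TBSOTf/2,6-lutidine gives methyl (3S,3aR,4S,8aR)-3-[(tert-butyldimethylsilyl)oxy]-8a-methyl-4-[(triethylsilyl)oxy]-1,2,3,3a,4,5,8,8a-octahydroazulene-6-carboxylate F8, and selective removal of the triethylsilyl group (PPTS, MeOH) returns 12.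

Step 14. The basic organometallic may enolise ketone 19, which would lead to β-elimination of the salicylate or epimerisation at C8, or it may attack the ester. The fallback sets out from 15 and comes back at 20; it postpones the esterification until after the C–C bond is made. Compound 15 is protected (PMB trichloroacetimidate, cat. Sc(OTf)3) as tert-butyl({(3S,3aS,4S,8aR)-4-[(4-methoxyphenyl)methoxy]-6,8a-dimethyl-1,2,3,3a,4,5,8,8a-octahydroazulen-3-yl}oxy)dimethylsilane F9. HF·pyridine gives (3S,3aR,4S,8aR)-4-[(4-methoxyphenyl)methoxy]-6,8a-dimethyl-1,2,3,3a,4,5,8,8a-octahydroazulen-3-ol F10. Dess–Martin oxidation gives (3aS,4S,8aR)-4-[(4-methoxyphenyl)methoxy]-6,8a-dimethyl-2,3a,4,5,8,8a-hexahydroazulen-3(1H)-one F11, a β-alkoxy ketone with a poor leaving group. i-PrMgCl/CeCl3 then gives (3R,3aS,4S,8aR)-4-[(4-methoxyphenyl)methoxy]-6,8a-dimethyl-3-(propan-2-yl)-1,2,3,3a,4,5,8,8a-octahydroazulen-3-ol F12. DDQ (CH2Cl2/pH 7 buffer) frees (3R,3aS,4S,8aR)-6,8a-dimethyl-3-(propan-2-yl)-1,2,3,3a,4,5,8,8a-octahydroazulene-3,4-diol F13. Its secondary alkoxide (NaHMDS, 1 equiv) opens 16 selectively, the tertiary hydroxyl staying free, to give 20.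

**Further compounds**

F1 | step 5 | 7-methyl-6-vinyl-1,4-dioxaspiro[4.4]non-6-ene | CC1=C(C=C)C2(CC1)OCCO2
F2 | step 5 | methyl (1S,2S)-1-ethenyl-2-(7-methyl-1,4-dioxaspiro[4.4]non-6-en-6-yl)cyclopropane-1-carboxylate | COC(=O)[C@]1(C=C)C[C@H]1C1=C(C)CCC12OCCO2
F3 | step 5 | methyl (8a'R)-8a'-methyl-1',2',5',8'-tetrahydro-8a'H-spiro[[1,3]dioxolane-2,3'-azulene]-6'-carboxylate | COC(=O)C1=CC[C@@]2(C)CCC3(OCCO3)C2=CC1
F4 | step 8 | methyl (3aR,4S,8aR)-8a-methyl-3-oxo-4-(4,4,5,5-tetramethyl-1,3,2-dioxaborolan-2-yl)-1,2,3,3a,4,5,8,8a-octahydroazulene-6-carboxylate | COC(=O)C1=CC[C@@]2(C)CCC(=O)[C@@H]2[C@@H](B3OC(C)(C)C(C)(C)O3)C1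
F5 | step 8 | methyl (3aS,4S,8aR)-4-hydroxy-8a-methyl-3-oxo-1,2,3,3a,4,5,8,8a-octahydroazulene-6-carboxylate | COC(=O)C1=CC[C@@]2(C)CCC(=O)[C@@H]2[C@@H](O)C1
F6 | step 8 | methyl (3aS,4S,8aR)-8a-methyl-3-oxo-4-[(triethylsilyl)oxy]-1,2,3,3a,4,5,8,8a-octahydroazulene-6-carboxylate | COC(=O)C1=CC[C@@]2(C)CCC(=O)[C@@H]2[C@@H](O[Si](CC)(CC)CC)C1
F7 | step 8 | methyl (3S,3aR,4S,8aR)-3-hydroxy-8a-methyl-4-[(triethylsilyl)oxy]-1,2,3,3a,4,5,8,8a-octahydroazulene-6-carboxylate | COC(=O)C1=CC[C@@]2(C)CC[C@H](O)[C@@H]2[C@@H](O[Si](CC)(CC)CC)C1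
F8 | step 8 | methyl (3S,3aR,4S,8aR)-3-[(tert-butyldimethylsilyl)oxy]-8a-methyl-4-[(triethylsilyl)oxy]-1,2,3,3a,4,5,8,8a-octahydroazulene-6-carboxylate | COC(=O)C1=CC[C@@]2(C)CC[C@H](O[Si](C)(C)C(C)(C)C)[C@@H]2[C@@H](O[Si](CC)(CC)CC)C1
F9 | step 14 | tert-butyl({(3S,3aS,4S,8aR)-4-[(4-methoxyphenyl)methoxy]-6,8a-dimethyl-1,2,3,3a,4,5,8,8a-octahydroazulen-3-yl}oxy)dimethylsilane | CC1=CC[C@@]2(C)CC[C@H](O[Si](C)(C)C(C)(C)C)[C@@H]2[C@@H](OCc2ccc(OC)cc2)C1
F10 | step 14 | (3S,3aR,4S,8aR)-4-[(4-methoxyphenyl)methoxy]-6,8a-dimethyl-1,2,3,3a,4,5,8,8a-octahydroazulen-3-ol | CC1=CC[C@@]2(C)CC[C@H](O)[C@@H]2[C@@H](OCc2ccc(OC)cc2)C1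
F11 | step 14 | (3aS,4S,8aR)-4-[(4-methoxyphenyl)methoxy]-6,8a-dimethyl-2,3a,4,5,8,8a-hexahydroazulen-3(1H)-one | CC1=CC[C@@]2(C)CCC(=O)[C@@H]2[C@@H](OCc2ccc(OC)cc2)C1
F12 | step 14 | (3R,3aS,4S,8aR)-4-[(4-methoxyphenyl)methoxy]-6,8a-dimethyl-3-(propan-2-yl)-1,2,3,3a,4,5,8,8a-octahydroazulen-3-ol | CC1=CC[C@@]2(C)CC[C@@](O)(C(C)C)[C@@H]2[C@@H](OCc2ccc(OC)cc2)C1
F13 | step 14 | (3R,3aS,4S,8aR)-6,8a-dimethyl-3-(propan-2-yl)-1,2,3,3a,4,5,8,8a-octahydroazulene-3,4-diol | CC1=CC[C@@]2(C)CC[C@@](O)(C(C)C)[C@@H]2[C@@H](O)C1
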